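All constants were chosen freely; the run is a simulation.

The substrate left over at the end of the run is what I chase, and the flow through the cycle gives it, since each turn eats one reagent and one substrate.

substrate 1.5 M; reagent 0.700 equiv; scavenger 0.300 equiv; free catalyst 0.091 mol%; time 25 min

    reagent + free catalyst ⇌ catalyst intermediate A (K1 = 9.0 /M, k1 = 47 /M/min)
    substrate + catalyst intermediate A ⇌ catalyst intermediate B (K2 = 0.84 /M, k2 = 210 /M/min)
    catalyst intermediate B → released group + catalyst intermediate C (k3 = 57 /min)
    catalyst intermediate C ⇌ catalyst intermediate D (K4 = 28, k4 = 670 /min)
    catalyst intermediate D → free catalyst + target (k5 = 42 /min)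
    reagent + released group ⇌ idle adduct, settled at all times (K6 = 1.3 /M)
    scavenger + released group → scavenged by-product (k7 = 0.053 /M/min)

- part of the substrate that has reacted at 25 min
- share of the unused reagent that is free and not bound as idle adduct, at 25 min

- what is said of released group includes idle adduct
- run time (flask): 25 min

The catalyst charge is 0.00136 M, far below the substrate. Catalyst intermediate B lasts 0.730 s against a run of 25 min. So I freeze the cycle at a steady state, with one flow through every form.

Catalyst intermediates B, C and D then take 0.0437 min per turn, whatever the concentrations. But catalyst intermediate A takes 0.0171 min at the charged substrate, with its way back counted. The charged reagent is 1.05 M, and free catalyst takes 0.0221 min there.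

These add to 0.0829 min, the time of one turn: the sum, over the forms of the catalyst, of each form's amount divided by the flow. The flow is the catalyst charge over this time.

So the flow starts at 0.0165 M/min. Run flat for 25 min, it uses 0.412 M. I take that from substrate and reagent and leave the idle adduct aside. The same sum there gives 0.105 min, a flow of 0.0130 M/min. The mean of the two flows gives 24.6 % reacted. I stop there and do not reckon the free share.

The forecast says 24.3 % (23.3 % to 25.3 %) and 81.5 % (79.5 % to 83.5 %), from this ground: “The catalyst cycle settles almost at once”. My figure stands a little higher.

The simulation gives 24.2 % and 80.9 %.

The flask is not at rest at 25 min. Its substrate and reagent there make the turn 0.109 min, against 0.0829 min, so target still forms at 0.0125 M/min. The same two passes on the neighbour flask with 0.420 equiv of reagent start from a turn of 0.0976 min, use 0.350 M, and end at 0.151 min. That gives 19.2 %; that flask gave 19.2 %. At 250 min the flask has 69.8 % reacted, with 0.126 % of the reagent, the limiting reagent, left.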